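**Plan**

1. Cuts: the (E)-alkene C–C bond at C6 of ring D (Heck); the C2–ring B bond together with the C3–O bond (epoxide of a C2=C3 enol ether opened by an aryl group); the O1–C8a bond of ring C (oxygen deletion); the indanone C1–C7a bond (Friedel–Crafts); the C4–ring A bond (1,4-addition).
2. Enabling feature: O1 of ring C lies between C2 and the aromatic carbon C8a of ring A, so ring C without O1 is the five-membered ring of a 3-arylindan-1-one whose carbonyl carbon is the future C2 and whose C3 is the future C4; a peracid puts O1 back by migration of C8a.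
3. Forward order: ring D aldehyde, enoate, aryl addition (C4), indanone on ring A, oxygen insertion to the ring C lactone, lactol, 4H-chromene, C3–O and C2–aryl in one flask, stilbene, free phenols.
4. Stereochemistry: C4 from the (S)-BINAP–rhodium 1,4-addition; C3 from epoxidation anti to the C4 aryl group; C2 from syn aryl transfer by the oxygen-bound aryl(dimethyl)alane (2,3-cis, 3,4-trans); the (E)-alkene from the Heck reaction.
5. Protecting groups: ring D is kept electron-poor as its bis-mesylate until the Friedel–Crafts closure, so that it is neither acylated by a second molecule nor attacks through its ortho oxygen; all phenols are then carried as silyl ethers so that fluoride alone ends the synthesis.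

Key step: step 10

Remark: chroman numbering (O1, C2, C3, C4, C4a, C5–C8, C8a) is used for rings C and A of all flavan-type compounds; ring B is the aryl group at C2, ring D the aryl group at C4; TBS = tert-butyldimethylsilyl, Ms = methylsulfonyl.

**Route**

Step 1
Reactants: 1 5-bromoresorcinol
Product: 3 2-bromo-4,6-dihydroxybenzaldehyde, via iminium chloride 2 (not isolated)
Conditions: POCl3, DMF, MeCN, −15 °C → rt; then H2O, 50 °C
Reagents that add atoms: N,N-dimethylformamide, CN(C)C=O; water, O
Why: Vilsmeier–Haack formylation of a resorcinol goes ortho to one hydroxyl and para to the other, which here is the carbon between OH and Br (the orcinol pattern), and warm water hydrolyses the iminium salt to the aldehyde.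

Step 2
Reactants: 3 2-bromo-4,6-dihydroxybenzaldehyde
Product: 4 2-bromo-4,6-bis(methylsulfonyloxy)benzaldehyde
Conditions: MsCl (2.4 equiv), Et3N, CH2Cl2, 0 °C
Reagents that add atoms: methanesulfonyl chloride, CS(=O)(=O)Cl
Why: O-Sulfonylation of both phenols, which turns ring D into an electron-poor arene that cannot be acylated and whose ortho oxygen cannot attack an acylium ion in step 7.

Step 3
Reactants: 4 2-bromo-4,6-bis(methylsulfonyloxy)benzaldehyde; 5 tert-butyl diethylphosphonoacetate
Product: 6 tert-butyl (E)-3-[2-bromo-4,6-bis(methylsulfonyloxy)phenyl]prop-2-enoate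
Conditions: 5 (1.2 equiv), NaH (1.1 equiv), THF, 0 °C; then 4, 0 °C → rt
Reagents that add atoms: none
Why: Horner–Wadsworth–Emmons olefination of an aromatic aldehyde by a stabilised phosphonate anion gives the (E)-enoate, and the tert-butyl ester is chosen because acid later removes it without touching the sulfonates.

Step 4
Reactants: 7 4-hydroxyphenylboronic acid
Product: 8 4-(methylsulfonyloxy)phenylboronic acid
Conditions: MsCl (1.1 equiv), Et3N, THF, 0 °C; aqueous HCl work-up
Reagents that add atoms: methanesulfonyl chloride, CS(=O)(=O)Cl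
Why: Chemoselective O-sulfonylation of the phenol, any boron–oxygen–sulfur anhydride being hydrolysed back to the boronic acid on aqueous work-up.

Step 5
Reactants: 6 tert-butyl (E)-enoate; 8 4-(methylsulfonyloxy)phenylboronic acid
Product: 9 tert-butyl (3R)-3-[2-bromo-4,6-bis(methylsulfonyloxy)phenyl]-3-[4-(methylsulfonyloxy)phenyl]propanoate
Conditions: Rh(acac)(C2H4)2 (3 mol %), (S)-BINAP (3.3 mol %), 8 (3 equiv), dioxane/H2O 10:1, 100 °C
Reagents that add atoms: none
Why: Rhodium-catalysed asymmetric 1,4-addition of an arylboronic acid to an (E)-enoate (Hayashi–Miyaura reaction), in which the aryl–rhodium–(S)-BINAP species should insert the alkene through its α-si face and so create the diarylmethine carbon with the (R) configuration needed for C4 (should the first sample prove to be the antipode, (R)-BINAP is used instead).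

Step 6
Reactants: 9 tert-butyl (3R)-diarylpropanoate
Product: 10 (3R)-3-[2-bromo-4,6-bis(methylsulfonyloxy)phenyl]-3-[4-(methylsulfonyloxy)phenyl]propanoic acid
Conditions: CF3CO2H, CH2Cl2, rt
Reagents that add atoms: none
Why: Acidolysis of the tert-butyl ester with loss of isobutene frees the carboxylic acid and leaves the aryl sulfonates, the aryl bromide and the stereocentre untouched.

Step 7
Reactants: 10 (3R)-diarylpropanoic acid
Product: 12 (3R)-3-[2-bromo-4,6-bis(methylsulfonyloxy)phenyl]-6-(methylsulfonyloxy)indan-1-one, via acid chloride 11 (not isolated)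
Conditions: (COCl)2, DMF (cat.), CH2Cl2, rt; then AlCl3 (3 equiv), CH2Cl2, 0.02 M, 0 °C → rt
Reagents that add atoms: none
Why: Intramolecular Friedel–Crafts acylation closes the five-membered ketone on ring A, the only ring with a free ortho position (ring D carries Br and OMs at both), in the manner of the 6-halo-1-indanone syntheses, while the sulfonylated ring D is too electron-poor to be acylated by a second molecule.

Step 8
Reactants: 12 (3R)-tris(mesyloxy)indanone
Product: 13 (3R)-3-(2-bromo-4,6-dihydroxyphenyl)-6-hydroxyindan-1-one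
Conditions: NaOH (2 M aq), MeOH/THF, 50 °C, argon; then aqueous HCl
Reagents that add atoms: none
Why: Alkaline hydrolysis of the three aryl methanesulfonates by attack of hydroxide at sulfur, which cannot epimerise C3 because that carbon is not α to the carbonyl, the trianionic substrate being a poor partner for aldol self-condensation.

Step 9
Reactants: 13 (3R)-trihydroxyindanone
Product: 14 (3R)-3-[2-bromo-4,6-bis(tert-butyldimethylsilyloxy)phenyl]-6-(tert-butyldimethylsilyloxy)indan-1-one
Conditions: t-BuMe2SiCl (3.6 equiv), imidazole, DMF, rt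
Reagents that add atoms: tert-butyldimethylsilyl chloride, CC(C)(C)[Si](C)(C)Cl
Why: Silylation of phenols with the silyl chloride and imidazole, giving ethers that should stand peracid, i-Bu2AlH, mild acid, dioxirane, the alane and the Heck conditions and fall to fluoride at the end.

Step 10
Reactants: 14 (3R)-tris(silyloxy)indanone
Product: 16 (4R)-4-[2-bromo-4,6-bis(tert-butyldimethylsilyloxy)phenyl]-7-(tert-butyldimethylsilyloxy)chroman-2-one, via Criegee adduct 15 (not isolated)
Conditions: mCPBA (2.5 equiv), NaHCO3, CH2Cl2, 0 °C → rt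
Reagents that add atoms: 3-chloroperoxybenzoic acid, OOC(=O)c1cccc(Cl)c1
Why: The peracid adds to the C1 carbonyl to give the Criegee adduct 15, and the aryl carbon C7a then migrates from C1 to the proximal peroxide oxygen as 3-chlorobenzoate leaves, so that O1 is inserted between the carbonyl carbon (future C2) and C7a (future C8a). The closest known reaction is the Baeyer–Villiger oxidation of 1-indanones to 3,4-dihydrocoumarins. The six-membered lactone of ring C arises by ring expansion through this 1,2-shift and not by a cyclisation, so no ring-closure mode has to be met. No stereocentre is formed, and C3 of the indanone, remote from the reacting carbonyl, is carried over unchanged as C4 (R). The step needs migration of the aryl carbon in preference to the C2 methylene, which the normal order aryl before primary alkyl should secure now that ring A bears a silyl ether in place of the electron-withdrawing sulfonate. The hydrogencarbonate buffer takes up the 3-chlorobenzoic acid, so that ring D and the aryl silyl ethers are not exposed to an acidic peracid that could hydroxylate or desilylate them.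

Step 11
Reactants: 16 (4R)-chroman-2-one
Product: 17 (4R)-4-[2-bromo-4,6-bis(tert-butyldimethylsilyloxy)phenyl]-7-(tert-butyldimethylsilyloxy)chroman-2-ol (both C2 epimers)
Conditions: i-Bu2AlH (1.1 equiv), toluene, −78 °C; aqueous potassium sodium tartrate
Reagents that add atoms: none
Why: Partial reduction of a lactone to the lactol by i-Bu2AlH, possible because the aluminium hemiacetal formed at −78 °C does not collapse to the aldehyde before work-up.

Step 12
Reactants: 17 (4R)-chroman-2-ol
Product: 18 (4R)-4-[2-bromo-4,6-bis(tert-butyldimethylsilyloxy)phenyl]-7-(tert-butyldimethylsilyloxy)-4H-chromene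
Conditions: pyridinium p-toluenesulfonate (10 mol %), 4 Å molecular sieves, toluene, 90 °C
Reagents that add atoms: none
Why: Acid-catalysed dehydration of a cyclic hemiacetal through the C2 oxocarbenium ion, which can lose a proton only from C3 and so gives the C2=C3 enol ether without touching C4.

Step 13
Reactants: 19 (4-bromophenoxy)(tert-butyl)dimethylsilane
Product: 21 [4-(tert-butyldimethylsilyloxy)phenyl]dimethylaluminium, via aryllithium 20 (not isolated)
Conditions: n-BuLi (1.0 equiv), Et2O/toluene, −78 → 0 °C; then Me2AlCl (1.0 equiv, hexane solution), −78 °C → rt; solution used as such in step 14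
Reagents that add atoms: dimethylaluminium chloride, C[Al](C)Cl
Why: Bromine–lithium exchange followed by salt metathesis (transmetalation) of the aryllithium with one equivalent of Me2AlCl gives the mixed aryl(dimethyl)alane, which carries one aryl group per aluminium and transfers its sp2 carbon in preference to the methyl groups.

Step 14
Reactants: 18 (4R)-4H-chromene; 21 aryl(dimethyl)alane
Product: 23 (2R,3R,4R)-4-[2-bromo-4,6-bis(tert-butyldimethylsilyloxy)phenyl]-7-(tert-butyldimethylsilyloxy)-2-[4-(tert-butyldimethylsilyloxy)phenyl]chroman-3-ol, via epoxide 22 (not isolated)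
Conditions: dimethyldioxirane (acetone solution, 1.2 equiv), CH2Cl2, −78 → 0 °C, evaporated cold; then 21 (3 equiv), toluene/Et2O, −78 → 0 °C; aqueous potassium sodium tartrate
Reagents that add atoms: dimethyldioxirane, CC1(C)OO1
Why: Epoxidation of the enol ether by the dioxirane on the face away from the pseudo-axial C4 aryl group, then opening of the acetal epoxide at C2 by the Lewis-acidic alane with transfer of its aryl group (in preference to methyl) from the oxygen-bound aluminium to the same face (the syn opening known for 1,2-anhydro sugars with organoalanes), which should set C3 with its oxygen trans to ring D and C2 with ring B cis to the new hydroxyl.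

Step 15
Reactants: 24 3,4-dihydroxybenzaldehyde
Product: 25 3,4-bis(tert-butyldimethylsilyloxy)benzaldehyde
Conditions: t-BuMe2SiCl (2.4 equiv), imidazole, DMF, rt
Reagents that add atoms: tert-butyldimethylsilyl chloride, CC(C)(C)[Si](C)(C)Cl
Why: Silylation of both phenols of the catechol under standard conditions, the aldehyde being inert.

Step 16
Reactants: 25 3,4-bis(tert-butyldimethylsilyloxy)benzaldehyde
Product: 26 3,4-bis(tert-butyldimethylsilyloxy)styrene
Conditions: Ph3PCH3Br, n-BuLi, THF, 0 °C; then 25, 0 °C → rt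
Reagents that add atoms: methyltriphenylphosphonium bromide, C[P+](c1ccccc1)(c1ccccc1)c1ccccc1.[Br-]
Why: Wittig methylenation with the non-stabilised ylide, run without free alkoxide so that the aryl silyl ethers are not cleaved.

Step 17
Reactants: 23 (2R,3R,4R)-bromo flavan-3-ol; 26 3,4-bis(tert-butyldimethylsilyloxy)styrene
Product: 27 (2R,3R,4R)-4-{2,4-bis(tert-butyldimethylsilyloxy)-6-[(E)-2-(3,4-bis(tert-butyldimethylsilyloxy)phenyl)ethenyl]phenyl}-7-(tert-butyldimethylsilyloxy)-2-[4-(tert-butyldimethylsilyloxy)phenyl]chroman-3-ol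
Conditions: Pd2(dba)3 (2.5 mol %), [HP(t-Bu)3]BF4 (10 mol %), Cy2NMe (1.5 equiv), dioxane, 80 °C
Reagents that add atoms: none
Why: Mizoroki–Heck coupling of the ortho-substituted aryl bromide with the styrene at a bulky trialkylphosphine complex of zerovalent palladium, where syn insertion and syn β-hydride elimination give the (E)-stilbene and the amine base leaves the free C3 hydroxyl and the silyl ethers alone.

Step 18
Reactants: 27 hexasilyl ether
Product: 28 (2R,3R,4R)-4-{2-[(E)-2-(3,4-dihydroxyphenyl)ethenyl]-4,6-dihydroxyphenyl}-2-(4-hydroxyphenyl)chroman-3,7-diol (CNP0170061.2)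
Conditions: Bu4NF (8 equiv), AcOH (8 equiv), THF, 0 °C → rt, argon
Reagents that add atoms: none
Why: Fluoride-mediated cleavage of the six aryl silyl ethers under acetic acid buffering, a deprotection that needs neither a Lewis acid nor hydrogen and therefore should spare the stilbene, the benzylic C2–O1 bond and all three stereocentres.

**Compound list**

1 | 5-bromoresorcinol | Oc1cc(O)cc(Br)c1 | starting material
2 | N-[(2-bromo-4,6-dihydroxyphenyl)methylidene]-N-methylmethanaminium chloride | C[N+](C)=Cc1c(O)cc(O)cc1Br.[Cl-] | intermediate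
3 | 2-bromo-4,6-dihydroxybenzaldehyde | O=Cc1c(O)cc(O)cc1Br | intermediate
4 | 2-bromo-4,6-bis(methylsulfonyloxy)benzaldehyde | O=Cc1c(OS(C)(=O)=O)cc(OS(C)(=O)=O)cc1Br | intermediate
5 | tert-butyl diethylphosphonoacetate | CCOP(=O)(CC(=O)OC(C)(C)C)OCC | starting material
6 | tert-butyl (E)-3-[2-bromo-4,6-bis(methylsulfonyloxy)phenyl]prop-2-enoate | CC(C)(C)OC(=O)/C=C/c1c(OS(C)(=O)=O)cc(OS(C)(=O)=O)cc1Br | intermediate
7 | 4-hydroxyphenylboronic acid | OB(O)c1ccc(O)cc1 | starting material
8 | 4-(methylsulfonyloxy)phenylboronic acid | CS(=O)(=O)Oc1ccc(B(O)O)cc1 | intermediate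
9 | tert-butyl (3R)-3-[2-bromo-4,6-bis(methylsulfonyloxy)phenyl]-3-[4-(methylsulfonyloxy)phenyl]propanoate | CC(C)(C)OC(=O)C[C@@H](c1c(OS(C)(=O)=O)cc(OS(C)(=O)=O)cc1Br)c1ccc(OS(C)(=O)=O)cc1 | intermediate
10 | (3R)-3-[2-bromo-4,6-bis(methylsulfonyloxy)phenyl]-3-[4-(methylsulfonyloxy)phenyl]propanoic acid | OC(=O)C[C@@H](c1c(OS(C)(=O)=O)cc(OS(C)(=O)=O)cc1Br)c1ccc(OS(C)(=O)=O)cc1 | intermediate
11 | (3R)-3-[2-bromo-4,6-bis(methylsulfonyloxy)phenyl]-3-[4-(methylsulfonyloxy)phenyl]propanoyl chloride | ClC(=O)C[C@@H](c1c(OS(C)(=O)=O)cc(OS(C)(=O)=O)cc1Br)c1ccc(OS(C)(=O)=O)cc1 | intermediate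
12 | (3R)-3-[2-bromo-4,6-bis(methylsulfonyloxy)phenyl]-6-(methylsulfonyloxy)indan-1-one | O=C1C[C@@H](c2c(OS(C)(=O)=O)cc(OS(C)(=O)=O)cc2Br)c2ccc(OS(C)(=O)=O)cc21 | intermediate
13 | (3R)-3-(2-bromo-4,6-dihydroxyphenyl)-6-hydroxyindan-1-one | O=C1C[C@@H](c2c(O)cc(O)cc2Br)c2ccc(O)cc21 | intermediate
14 | (3R)-3-[2-bromo-4,6-bis(TBS-oxy)phenyl]-6-(TBS-oxy)indan-1-one | O=C1C[C@@H](c2c(O[Si](C)(C)C(C)(C)C)cc(O[Si](C)(C)C(C)(C)C)cc2Br)c2ccc(O[Si](C)(C)C(C)(C)C)cc21 | intermediate
15 | Criegee adduct of 14: (3R)-1-hydroxy-1-(3-chlorobenzoylperoxy)indane with the substituents of 14, C1 configuration undefined | OC1(OOC(=O)c2cccc(Cl)c2)C[C@@H](c2c(O[Si](C)(C)C(C)(C)C)cc(O[Si](C)(C)C(C)(C)C)cc2Br)c2ccc(O[Si](C)(C)C(C)(C)C)cc21 | intermediate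
16 | (4R)-4-[2-bromo-4,6-bis(TBS-oxy)phenyl]-7-(TBS-oxy)chroman-2-one | O=C1C[C@@H](c2c(O[Si](C)(C)C(C)(C)C)cc(O[Si](C)(C)C(C)(C)C)cc2Br)c2ccc(O[Si](C)(C)C(C)(C)C)cc2O1 | intermediate
17 | (4R)-4-[2-bromo-4,6-bis(TBS-oxy)phenyl]-7-(TBS-oxy)chroman-2-ol, both C2 epimers | OC1C[C@@H](c2c(O[Si](C)(C)C(C)(C)C)cc(O[Si](C)(C)C(C)(C)C)cc2Br)c2ccc(O[Si](C)(C)C(C)(C)C)cc2O1 | intermediate
18 | (4R)-4-[2-bromo-4,6-bis(TBS-oxy)phenyl]-7-(TBS-oxy)-4H-chromene | C1=C[C@@H](c2c(O[Si](C)(C)C(C)(C)C)cc(O[Si](C)(C)C(C)(C)C)cc2Br)c2ccc(O[Si](C)(C)C(C)(C)C)cc2O1 | intermediate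
19 | (4-bromophenoxy)(tert-butyl)dimethylsilane | Brc1ccc(O[Si](C)(C)C(C)(C)C)cc1 | starting material
20 | [4-(TBS-oxy)phenyl]lithium | [Li]c1ccc(O[Si](C)(C)C(C)(C)C)cc1 | intermediate
21 | [4-(TBS-oxy)phenyl]dimethylaluminium | C[Al](C)c1ccc(O[Si](C)(C)C(C)(C)C)cc1 | intermediate
22 | (2S,3R,4R)-2,3-epoxy-4-[2-bromo-4,6-bis(TBS-oxy)phenyl]-7-(TBS-oxy)chromane, oxirane oxygen on the face opposite ring D | O1c2cc(O[Si](C)(C)C(C)(C)C)ccc2[C@H](c2c(O[Si](C)(C)C(C)(C)C)cc(O[Si](C)(C)C(C)(C)C)cc2Br)[C@H]2O[C@@H]12 | intermediate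
23 | (2R,3R,4R)-4-[2-bromo-4,6-bis(TBS-oxy)phenyl]-7-(TBS-oxy)-2-[4-(TBS-oxy)phenyl]chroman-3-ol (2,3-cis, 3,4-trans) | CC(C)(C)[Si](C)(C)Oc1ccc([C@H]2Oc3cc(O[Si](C)(C)C(C)(C)C)ccc3[C@H](c3c(O[Si](C)(C)C(C)(C)C)cc(O[Si](C)(C)C(C)(C)C)cc3Br)[C@H]2O)cc1 | intermediate
24 | 3,4-dihydroxybenzaldehyde | O=Cc1ccc(O)c(O)c1 | starting material
25 | 3,4-bis(TBS-oxy)benzaldehyde | O=Cc1ccc(O[Si](C)(C)C(C)(C)C)c(O[Si](C)(C)C(C)(C)C)c1 | intermediate
26 | 3,4-bis(TBS-oxy)styrene | C=Cc1ccc(O[Si](C)(C)C(C)(C)C)c(O[Si](C)(C)C(C)(C)C)c1 | intermediate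
27 | (2R,3R,4R)-4-{2,4-bis(TBS-oxy)-6-[(E)-2-(3,4-bis(TBS-oxy)phenyl)ethenyl]phenyl}-7-(TBS-oxy)-2-[4-(TBS-oxy)phenyl]chroman-3-ol | CC(C)(C)[Si](C)(C)Oc1ccc([C@H]2Oc3cc(O[Si](C)(C)C(C)(C)C)ccc3[C@H](c3c(O[Si](C)(C)C(C)(C)C)cc(O[Si](C)(C)C(C)(C)C)cc3/C=C/c3ccc(O[Si](C)(C)C(C)(C)C)c(O[Si](C)(C)C(C)(C)C)c3)[C@H]2O)cc1 | intermediate
28 | (2R,3R,4R)-4-{2-[(E)-2-(3,4-dihydroxyphenyl)ethenyl]-4,6-dihydroxyphenyl}-2-(4-hydroxyphenyl)chroman-3,7-diol | Oc1ccc([C@H]2Oc3cc(O)ccc3[C@H](c3c(O)cc(O)cc3/C=C/c3ccc(O)c(O)c3)[C@H]2O)cc1 | target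

**Step count and risks**

Total: 18 steps. Longest linear sequence: 14 steps (steps 1, 2, 3, 5, 6, 7, 8, 9, 10, 11, 12, 14, 17, 18).

Steps most likely to fail, highest risk first:

Step 14. The Lewis-acidic alane may trigger a 1,2-hydride shift in the acetal epoxide (collapse towards the chroman-3-one) before an aryl group is transferred. A methyl group of the mixed alane may be transferred in competition with the aryl group. The aryl group may also be delivered to the face opposite the oxygen, which loses the 2,3-cis relationship, or the epoxidation may lose its face selectivity.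

Step 5. Insertion of the di-ortho-substituted alkene into the aryl–rhodium bond may be so slow that protodeboronation of 8 uses up the reagent, or the two ortho substituents may erode the face selectivity. The fallback replaces asymmetric catalysis by resolution; it sets out from 6 and 8 and returns at 10. The addition would be run without a chiral ligand with the more active [Rh(OH)(cod)]2 (dioxane/H2O, 50 °C) to give the racemic ester F1. CF3CO2H would give the racemic acid F2. Crystallisation with 1-phenylethylamine, of the handedness that makes the (3R)-salt the less soluble one, should give the diastereomerically pure ammonium salt F3 of the (3R)-acid; one trial crystallisation settles the choice. Aqueous HCl then liberates 10.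

Step 12. Under the acidic dehydration the electron-rich 4-aryl-4H-chromene may be reprotonated and then dimerise or disproportionate, or the lactol may react through its open hydroxy-aldehyde form. The fallback avoids both the free lactol and protic acid; it sets out from lactone 16 and returns at 18. i-Bu2AlH at −78 °C followed by Ac2O, pyridine and 4-(dimethylamino)pyridine would trap the aluminium hemiacetal as the 2-acetoxychroman F4 (reductive acetylation). Me3SiOTf with i-Pr2NEt in CH2Cl2 (−78 → 0 °C) should then ionise the acetate and remove the C3 proton under basic, non-protic conditions to give 18.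

**Further compounds**

F1 | step 5 | racemic tert-butyl 3-[2-bromo-4,6-bis(methylsulfonyloxy)phenyl]-3-[4-(methylsulfonyloxy)phenyl]propanoate | CC(C)(C)OC(=O)CC(c1c(OS(C)(=O)=O)cc(OS(C)(=O)=O)cc1Br)c1ccc(OS(C)(=O)=O)cc1
F2 | step 5 | racemic 3-[2-bromo-4,6-bis(methylsulfonyloxy)phenyl]-3-[4-(methylsulfonyloxy)phenyl]propanoic acid | OC(=O)CC(c1c(OS(C)(=O)=O)cc(OS(C)(=O)=O)cc1Br)c1ccc(OS(C)(=O)=O)cc1
F3 | step 5 | 1-phenylethylammonium (3R)-3-[2-bromo-4,6-bis(methylsulfonyloxy)phenyl]-3-[4-(methylsulfonyloxy)phenyl]propanoate, one diastereomer, configuration of the amine not encoded in the SMILES | CC([NH3+])c1ccccc1.[O-]C(=O)C[C@@H](c1c(OS(C)(=O)=O)cc(OS(C)(=O)=O)cc1Br)c1ccc(OS(C)(=O)=O)cc1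
F4 | step 12 | (4R)-4-[2-bromo-4,6-bis(TBS-oxy)phenyl]-7-(TBS-oxy)chroman-2-yl acetate, both C2 epimers | CC(=O)OC1C[C@@H](c2c(O[Si](C)(C)C(C)(C)C)cc(O[Si](C)(C)C(C)(C)C)cc2Br)c2ccc(O[Si](C)(C)C(C)(C)C)cc2O1
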